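**Retrosynthetic overview**
- The target is made by desilylation of spirodienone 22, which comes from phenol 20 by a dearomatising para-spirocyclisation with a trivalent-iodine oxidant. This last C–C bond closes the seven-membered ring and creates the cyclohexadienone in one step; both aromatic rings are bought.
- Phenol 20 is an all-syn 1,4-diaryl-2,3-dimethylbutan-1-ol derivative. Its C3 methyl comes from hydroboration of 1,1-disubstituted alkene 15 followed by deoxygenation of the CH2OH group.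
- Alkene 15 comes from benzyl ketone 14, made from Weinreb amide 11 and a benzylic Grignard reagent derived from syringaldehyde.
- The Weinreb amide comes from the key C–C bond formation: an Evans syn aldol between 3,4,5-trimethoxybenzaldehyde and (R)-4-benzyl-3-propanoyloxazolidin-2-one, which sets the carbinol and adjacent methyl centres.

Assumption: the spiro carbon is not stereogenic (the dienone ring is symmetric), so three stereocentres are set, read from the SMILES as 7R, 8S, 9R (benzo[7]annulene numbering); (R)-4-benzyl-3-propanoyl-1,3-oxazolidin-2-one is taken as commercial.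

**Route**

Step 1
Reactants: 1 syringaldehyde (4-hydroxy-3,5-dimethoxybenzaldehyde)
Product: 2 4-(benzyloxy)-3,5-dimethoxybenzaldehyde
Conditions: BnBr, K2CO3, DMF, 60 °C
Reagents that add atoms: benzyl bromide, BrCc1ccccc1
Why: Williamson etherification of the phenoxide; benzyl masks the phenol until step 12.

Step 2
Reactants: 2 4-(benzyloxy)-3,5-dimethoxybenzaldehyde
Product: 3 [4-(benzyloxy)-3,5-dimethoxyphenyl]methanol
Conditions: NaBH4, MeOH, 0 °C
Reagents that add atoms: none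
Why: Hydride reduction of the aryl aldehyde to the benzylic alcohol; nothing else in the molecule is reducible.

Step 3
Reactants: 3 [4-(benzyloxy)-3,5-dimethoxyphenyl]methanol
Product: 4 2-(benzyloxy)-5-(chloromethyl)-1,3-dimethoxybenzene
Conditions: SOCl2, CH2Cl2, 0 °C; used crude
Reagents that add atoms: thionyl chloride, O=S(Cl)Cl
Why: Chlorodehydroxylation of an electron-rich benzylic alcohol through its chlorosulfite is fast and clean at 0 °C.

Step 4
Reactants: 5 (R)-4-benzyl-3-propanoyl-1,3-oxazolidin-2-one; 6 3,4,5-trimethoxybenzaldehyde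
Product: 9 (4R)-4-benzyl-3-[(2R,3R)-3-hydroxy-2-methyl-3-(3,4,5-trimethoxyphenyl)propanoyl]-1,3-oxazolidin-2-one, via Z dibutylboron enolate 7 (not isolated), via dibutylboron aldolate 8 (not isolated)
Conditions: Bu2BOTf, i-Pr2NEt, CH2Cl2, 0 °C; then 6, −78 → 0 °C; then aq. NaH2PO4/Na2HPO4 (pH 7), MeOH, 30% H2O2, 0 °C
Reagents that add atoms: none
Why: Evans syn aldol: the Z boron enolate reacts through a closed Zimmerman–Traxler chair on the face away from the auxiliary benzyl group, so the (R)-auxiliary sets both new centres as 2R,3R (syn; the future C8 and C9), typically with dr above 95:5.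

Step 5
Reactants: 9 the aldol adduct
Product: 10 (2R,3R)-3-hydroxy-N-methoxy-N,2-dimethyl-3-(3,4,5-trimethoxyphenyl)propanamide
Conditions: MeNH(OMe)·HCl, AlMe3, THF, −20 → 0 °C; aqueous work-up
Reagents that add atoms: N,O-dimethylhydroxylamine hydrochloride, CNOC.Cl
Why: Aluminium-amide transamidation to the Weinreb amide, assisted by chelation of the free β-hydroxyl, releases the auxiliary without touching either stereocentre.

Step 6
Reactants: 10 the hydroxy Weinreb amide
Product: 11 (2R,3R)-3-[(tert-butyldimethylsilyl)oxy]-N-methoxy-N,2-dimethyl-3-(3,4,5-trimethoxyphenyl)propanamide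
Conditions: TBSOTf, 2,6-lutidine, CH2Cl2, −78 → 0 °C
Reagents that add atoms: tert-butyldimethylsilyl triflate, CC(C)(C)[Si](C)(C)OS(=O)(=O)C(F)(F)F
Why: Silylation of the secondary benzylic alcohol blocks retro-aldol and elimination pathways and later prevents O-attack on the oxidised phenol in step 13.

Step 7
Reactants: 4 2-(benzyloxy)-5-(chloromethyl)-1,3-dimethoxybenzene; 11 the silylated Weinreb amide
Product: 14 (3R,4R)-1-[4-(benzyloxy)-3,5-dimethoxyphenyl]-4-[(tert-butyldimethylsilyl)oxy]-3-methyl-4-(3,4,5-trimethoxyphenyl)butan-2-one, via benzylic Grignard reagent 12 (not isolated), via chloromagnesium hemiaminal adduct 13 (not isolated)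
Conditions: Mg turnings (excess), THF, 0 °C, slow addition of 4; then 11, −20 → 0 °C; aqueous work-up
Reagents that add atoms: none
Why: Grignard acylation of a Weinreb amide: the chelated tetrahedral adduct stops over-addition and shields the α-stereocentre from enolisation until work-up.

Step 8
Reactants: 14 the benzyl ketone
Product: 15 tert-butyl{[(1R,2S)-3-{[4-(benzyloxy)-3,5-dimethoxyphenyl]methyl}-2-methyl-1-(3,4,5-trimethoxyphenyl)but-3-en-1-yl]oxy}dimethylsilane
Conditions: Cp2TiMe2, toluene, 70 °C, dark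
Reagents that add atoms: dimethyltitanocene, C[Ti](C)(C1C=CC=C1)C1C=CC=C1
Why: Petasis methylenation through Cp2Ti=CH2 is non-basic, so the readily enolised benzyl ketone is olefinated without epimerising the α-centre or eliminating the β-silyloxy group.

Step 9
Reactants: 15 the 1,1-disubstituted alkene
Product: 17 (2R,3S,4R)-2-{[4-(benzyloxy)-3,5-dimethoxyphenyl]methyl}-4-[(tert-butyldimethylsilyl)oxy]-3-methyl-4-(3,4,5-trimethoxyphenyl)butan-1-ol, via B-alkyl-9-BBN adduct 16 (not isolated)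
Conditions: 9-BBN, THF, 0 → 50 °C; then 3 M NaOH, 30% H2O2, 0 °C → rt; minor epimer removed by chromatography
Reagents that add atoms: hydrogen peroxide, OO
Why: Anti-Markovnikov hydroboration–oxidation under 1,2-induction by allylic strain: 9-BBN attacks the face anti to the large CH(OTBS)Ar group in the conformer whose allylic H eclipses the methylene, which places the new CH2OH syn to the existing methyl (new centre 2R).

Step 10
Reactants: 17 the primary alcohol
Product: 18 (2R,3S,4R)-2-{[4-(benzyloxy)-3,5-dimethoxyphenyl]methyl}-4-[(tert-butyldimethylsilyl)oxy]-3-methyl-4-(3,4,5-trimethoxyphenyl)butyl 4-methylbenzenesulfonate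
Conditions: TsCl, Et3N, DMAP (cat.), CH2Cl2, 0 °C → rt
Reagents that add atoms: 4-toluenesulfonyl chloride, Cc1ccc(cc1)S(Cl)(=O)=O
Why: Sulfonylation of the only free hydroxyl turns it into a leaving group.

Step 11
Reactants: 18 the tosylate
Product: 19 {[(1R,2S,3R)-4-[4-(benzyloxy)-3,5-dimethoxyphenyl]-2,3-dimethyl-1-(3,4,5-trimethoxyphenyl)butyl]oxy}(tert-butyl)dimethylsilane
Conditions: LiEt3BH, THF, 0 °C → rt
Reagents that add atoms: none
Why: SN2 hydride displacement of the primary tosylate converts CH2OTs into CH3 and completes the syn 2,3-dimethyl pair without touching the silyl or benzyl ethers.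

Step 12
Reactants: 19 the benzyl ether
Product: 20 4-[(2R,3S,4R)-4-[(tert-butyldimethylsilyl)oxy]-2,3-dimethyl-4-(3,4,5-trimethoxyphenyl)butyl]-2,6-dimethoxyphenol
Conditions: H2 (1 atm), 10% Pd/C, EtOAc, rt
Reagents that add atoms: none
Why: Catalytic hydrogenolysis cleaves the aryl benzyl ether quickly, while in neutral EtOAc the benzylic silyl ether and the aryl methyl ethers are left alone.

Step 13
Reactants: 20 the phenol
Product: 22 (7R,8S,9R)-9-[(tert-butyldimethylsilyl)oxy]-2,3,3',4,5'-pentamethoxy-7,8-dimethyl-6,7,8,9-tetrahydrospiro[benzo[7]annulene-5,1'-cyclohexa[2,5]dien]-4'-one, via aryloxy phenyl iodine trifluoroacetate 21 (not isolated)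
Conditions: PhI(OCOCF3)2, CF3CH2OH (0.01 M), −40 °C; NaHCO3 quench
Reagents that add atoms: none
Why: Oxidative dearomatising spirocyclisation (intramolecular para phenol–arene coupling): the ring-A carbon ortho to the side chain and para to a methoxy group attacks the para carbon of the activated phenol, closing the seven-membered ring; the dienone is symmetric, so no new stereocentre forms.

Step 14
Reactants: 22 the silylated spirodienone
Product: 23 (7R,8S,9R)-9-hydroxy-2,3,3',4,5'-pentamethoxy-7,8-dimethyl-6,7,8,9-tetrahydrospiro[benzo[7]annulene-5,1'-cyclohexa[2,5]dien]-4'-one (CNP0288561.1)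
Conditions: TBAF, AcOH (1:1), THF, 0 °C → rt
Reagents that add atoms: none
Why: Fluoride-mediated desilylation buffered with AcOH keeps the medium non-basic, so the cross-conjugated dienone and the benzylic alcohol survive.

**Compound list**
1 | syringaldehyde | COc1cc(C=O)cc(OC)c1O | starting material
2 | 4-(benzyloxy)-3,5-dimethoxybenzaldehyde | COc1cc(C=O)cc(OC)c1OCc1ccccc1 | intermediate
3 | [4-(benzyloxy)-3,5-dimethoxyphenyl]methanol | COc1cc(CO)cc(OC)c1OCc1ccccc1 | intermediate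
4 | 2-(benzyloxy)-5-(chloromethyl)-1,3-dimethoxybenzene | COc1cc(CCl)cc(OC)c1OCc1ccccc1 | intermediate
5 | (R)-4-benzyl-3-propanoyl-1,3-oxazolidin-2-one | CCC(=O)N1[C@H](Cc2ccccc2)COC1=O | starting material
6 | 3,4,5-trimethoxybenzaldehyde | COc1cc(C=O)cc(OC)c1OC | starting material
7 | Z dibutylboron enolate of 5 | C/C=C(\OB(CCCC)CCCC)N1[C@H](Cc2ccccc2)COC1=O | intermediate
8 | dibutylboron aldolate of 9 | O=C([C@H](C)[C@@H](OB(CCCC)CCCC)c1cc(OC)c(OC)c(OC)c1)N1[C@H](Cc2ccccc2)COC1=O | intermediate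
9 | (4R)-4-benzyl-3-[(2R,3R)-3-hydroxy-2-methyl-3-(3,4,5-trimethoxyphenyl)propanoyl]-1,3-oxazolidin-2-one | O=C([C@H](C)[C@@H](O)c1cc(OC)c(OC)c(OC)c1)N1[C@H](Cc2ccccc2)COC1=O | intermediate
10 | (2R,3R)-3-hydroxy-N-methoxy-N,2-dimethyl-3-(3,4,5-trimethoxyphenyl)propanamide | CON(C)C(=O)[C@H](C)[C@@H](O)c1cc(OC)c(OC)c(OC)c1 | intermediate
11 | (2R,3R)-3-[(tert-butyldimethylsilyl)oxy]-N-methoxy-N,2-dimethyl-3-(3,4,5-trimethoxyphenyl)propanamide | CON(C)C(=O)[C@H](C)[C@@H](O[Si](C)(C)C(C)(C)C)c1cc(OC)c(OC)c(OC)c1 | intermediate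
12 | [4-(benzyloxy)-3,5-dimethoxybenzyl]magnesium chloride | COc1cc(C[Mg]Cl)cc(OC)c1OCc1ccccc1 | intermediate
13 | chloromagnesium alkoxide of the N-methoxy-N-methyl hemiaminal from 11 and 12 | CON(C)C(O[Mg]Cl)(Cc1cc(OC)c(OCc2ccccc2)c(OC)c1)[C@H](C)[C@@H](O[Si](C)(C)C(C)(C)C)c1cc(OC)c(OC)c(OC)c1 | intermediate
14 | (3R,4R)-1-[4-(benzyloxy)-3,5-dimethoxyphenyl]-4-[(tert-butyldimethylsilyl)oxy]-3-methyl-4-(3,4,5-trimethoxyphenyl)butan-2-one | O=C(Cc1cc(OC)c(OCc2ccccc2)c(OC)c1)[C@H](C)[C@@H](O[Si](C)(C)C(C)(C)C)c1cc(OC)c(OC)c(OC)c1 | intermediate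
15 | tert-butyl{[(1R,2S)-3-{[4-(benzyloxy)-3,5-dimethoxyphenyl]methyl}-2-methyl-1-(3,4,5-trimethoxyphenyl)but-3-en-1-yl]oxy}dimethylsilane | C=C(Cc1cc(OC)c(OCc2ccccc2)c(OC)c1)[C@H](C)[C@@H](O[Si](C)(C)C(C)(C)C)c1cc(OC)c(OC)c(OC)c1 | intermediate
16 | 9-[(2R,3S,4R)-2-{[4-(benzyloxy)-3,5-dimethoxyphenyl]methyl}-4-[(tert-butyldimethylsilyl)oxy]-3-methyl-4-(3,4,5-trimethoxyphenyl)butyl]-9-borabicyclo[3.3.1]nonane | COc1cc(C[C@@H](CB2C3CCCC2CCC3)[C@H](C)[C@@H](O[Si](C)(C)C(C)(C)C)c2cc(OC)c(OC)c(OC)c2)cc(OC)c1OCc1ccccc1 | intermediate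
17 | (2R,3S,4R)-2-{[4-(benzyloxy)-3,5-dimethoxyphenyl]methyl}-4-[(tert-butyldimethylsilyl)oxy]-3-methyl-4-(3,4,5-trimethoxyphenyl)butan-1-ol | COc1cc(C[C@@H](CO)[C@H](C)[C@@H](O[Si](C)(C)C(C)(C)C)c2cc(OC)c(OC)c(OC)c2)cc(OC)c1OCc1ccccc1 | intermediate
18 | (2R,3S,4R)-2-{[4-(benzyloxy)-3,5-dimethoxyphenyl]methyl}-4-[(tert-butyldimethylsilyl)oxy]-3-methyl-4-(3,4,5-trimethoxyphenyl)butyl 4-methylbenzenesulfonate | COc1cc(C[C@@H](COS(=O)(=O)c2ccc(C)cc2)[C@H](C)[C@@H](O[Si](C)(C)C(C)(C)C)c2cc(OC)c(OC)c(OC)c2)cc(OC)c1OCc1ccccc1 | intermediate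
19 | {[(1R,2S,3R)-4-[4-(benzyloxy)-3,5-dimethoxyphenyl]-2,3-dimethyl-1-(3,4,5-trimethoxyphenyl)butyl]oxy}(tert-butyl)dimethylsilane | COc1cc(C[C@@H](C)[C@H](C)[C@@H](O[Si](C)(C)C(C)(C)C)c2cc(OC)c(OC)c(OC)c2)cc(OC)c1OCc1ccccc1 | intermediate
20 | 4-[(2R,3S,4R)-4-[(tert-butyldimethylsilyl)oxy]-2,3-dimethyl-4-(3,4,5-trimethoxyphenyl)butyl]-2,6-dimethoxyphenol | COc1cc(C[C@@H](C)[C@H](C)[C@@H](O[Si](C)(C)C(C)(C)C)c2cc(OC)c(OC)c(OC)c2)cc(OC)c1O | intermediate
21 | aryloxy(phenyl)iodine trifluoroacetate of phenol 20 | COc1cc(C[C@@H](C)[C@H](C)[C@@H](O[Si](C)(C)C(C)(C)C)c2cc(OC)c(OC)c(OC)c2)cc(OC)c1OI(OC(=O)C(F)(F)F)c1ccccc1 | intermediate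
22 | (7R,8S,9R)-9-[(tert-butyldimethylsilyl)oxy]-2,3,3',4,5'-pentamethoxy-7,8-dimethyl-6,7,8,9-tetrahydrospiro[benzo[7]annulene-5,1'-cyclohexa[2,5]dien]-4'-one | COC1=CC2(C=C(OC)C1=O)C[C@@H](C)[C@H](C)[C@@H](O[Si](C)(C)C(C)(C)C)c1cc(OC)c(OC)c(OC)c12 | intermediate
23 | (7R,8S,9R)-9-hydroxy-2,3,3',4,5'-pentamethoxy-7,8-dimethyl-6,7,8,9-tetrahydrospiro[benzo[7]annulene-5,1'-cyclohexa[2,5]dien]-4'-one (CNP0288561.1) | COC1=CC2(C=C(OC)C1=O)C[C@@H](C)[C@H](C)[C@@H](O)c1cc(OC)c(OC)c(OC)c12 | target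

**Step count**
Total: 14 steps. Longest linear sequence: 11 steps (steps 4–14 from 5 and 6; equally steps 1–3 and 7–14 from 1).

**Steps most likely to fail, with fallbacks**

Step 7. The electron-rich benzylic chloride can undergo Wurtz coupling during Grignard formation, leaving too little reagent for the acylation. The fallback sets out from 4 (and uses 11) and comes back at 14. Chloride 4 is displaced with PhSO2Na in DMF to give 2-(benzyloxy)-1,3-dimethoxy-5-[(phenylsulfonyl)methyl]benzene F1. Deprotonation with n-BuLi in THF at −78 °C gives [4-(benzyloxy)-3,5-dimethoxyphenyl](phenylsulfonyl)methyllithium F2. Two equivalents of F2 acylate Weinreb amide 11 to (3R,4R)-1-[4-(benzyloxy)-3,5-dimethoxyphenyl]-4-[(tert-butyldimethylsilyl)oxy]-3-methyl-1-(phenylsulfonyl)-4-(3,4,5-trimethoxyphenyl)butan-2-one F3, as a mixture at the sulfonyl-bearing carbon. Reductive desulfonylation with SmI2 in THF/MeOH at −78 °C then gives ketone 14.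

Step 9. The facial selectivity of the hydroboration rests on substrate control and may be lower than hoped with the bulky benzylic substituent on the alkene. The fallback sets out from 15 and comes back at 19, bypassing steps 9–11. TBAF/AcOH in THF frees (1R,2S)-3-{[4-(benzyloxy)-3,5-dimethoxyphenyl]methyl}-2-methyl-1-(3,4,5-trimethoxyphenyl)but-3-en-1-ol F4. Hydroxyl-directed hydrogenation with [Ir(cod)(PCy3)(py)]PF6 (H2 1 atm, CH2Cl2) delivers hydrogen from the face held by the carbinol oxygen. With the C2 methyl turned away from the benzylic CH2 (least A(1,2) strain) this is the same face that 9-BBN attacks, and the product is (1R,2S,3R)-4-[4-(benzyloxy)-3,5-dimethoxyphenyl]-2,3-dimethyl-1-(3,4,5-trimethoxyphenyl)butan-1-ol F5. The sense of induction is argued from a model and the dr would need checking. TBSOTf/2,6-lutidine then re-silylates F5 to 19.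

Step 13. Closing a seven-membered ring on a flexible chain may lose to solvent capture or intermolecular coupling, and the acid released can trigger dienone–phenol rearrangement. The fallback sets out from 20 and comes back at 22, separating oxidation from C–C bond formation. PhI(OAc)2 in MeOH at 0 °C traps the oxidised phenol with solvent to give the isolable quinol ether 4-[(2R,3S,4R)-4-[(tert-butyldimethylsilyl)oxy]-2,3-dimethyl-4-(3,4,5-trimethoxyphenyl)butyl]-2,4,6-trimethoxycyclohexa-2,5-dien-1-one F6. BF3·OEt2 (0.2 equiv) in dilute CH2Cl2 at −78 °C, quenched cold with Et3N, ionises the tertiary methoxy group; the tethered trimethoxyphenyl ring captures the cation at the same carbon to give 22. The cold quench is needed because the same Lewis acid promotes rearrangement of the product when warm.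

**Further compounds**
F1 | step 7 | 2-(benzyloxy)-1,3-dimethoxy-5-[(phenylsulfonyl)methyl]benzene | COc1cc(CS(=O)(=O)c2ccccc2)cc(OC)c1OCc1ccccc1
F2 | step 7 | [4-(benzyloxy)-3,5-dimethoxyphenyl](phenylsulfonyl)methyllithium | [Li]C(c1cc(OC)c(OCc2ccccc2)c(OC)c1)S(=O)(=O)c1ccccc1
F3 | step 7 | (3R,4R)-1-[4-(benzyloxy)-3,5-dimethoxyphenyl]-4-[(tert-butyldimethylsilyl)oxy]-3-methyl-1-(phenylsulfonyl)-4-(3,4,5-trimethoxyphenyl)butan-2-one | O=C(C(c1cc(OC)c(OCc2ccccc2)c(OC)c1)S(=O)(=O)c1ccccc1)[C@H](C)[C@@H](O[Si](C)(C)C(C)(C)C)c1cc(OC)c(OC)c(OC)c1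
F4 | step 9 | (1R,2S)-3-{[4-(benzyloxy)-3,5-dimethoxyphenyl]methyl}-2-methyl-1-(3,4,5-trimethoxyphenyl)but-3-en-1-ol | C=C(Cc1cc(OC)c(OCc2ccccc2)c(OC)c1)[C@H](C)[C@@H](O)c1cc(OC)c(OC)c(OC)c1
F5 | step 9 | (1R,2S,3R)-4-[4-(benzyloxy)-3,5-dimethoxyphenyl]-2,3-dimethyl-1-(3,4,5-trimethoxyphenyl)butan-1-ol | COc1cc(C[C@@H](C)[C@H](C)[C@@H](O)c2cc(OC)c(OC)c(OC)c2)cc(OC)c1OCc1ccccc1
F6 | step 13 | 4-[(2R,3S,4R)-4-[(tert-butyldimethylsilyl)oxy]-2,3-dimethyl-4-(3,4,5-trimethoxyphenyl)butyl]-2,4,6-trimethoxycyclohexa-2,5-dien-1-one | COC1=CC(OC)(C[C@@H](C)[C@H](C)[C@@H](O[Si](C)(C)C(C)(C)C)c2cc(OC)c(OC)c(OC)c2)C=C(OC)C1=O
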